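**Retrosynthetic overview**
1. The last step is a debenzylation. The oxane is the only ring that is built (step 10 of 11), and both benzene rings come from simple phenols.
2. Oxane ⇒ Prins cyclisation (forms O1–C2, C2–C3 and C4–O) of an (S)-1-arylhex-5-en-3-ol with O-acetylsyringaldehyde. The carbinol centre controls the other two stereocentres.
3. Homoallylic alcohol ⇒ Brown allylation of a 3-arylpropanal ⇒ Jeffery–Heck reaction of an aryl iodide with allyl alcohol ⇒ catechol (O-methylation, para-iodination, O-benzylation).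
4. O-Acetylsyringaldehyde ⇒ syringaldehyde ⇒ Cu-catalysed double methoxylation of 3,5-dibromo-4-hydroxybenzaldehyde ⇒ ring bromination, then side-chain bromination, of p-cresol.

Assumption: compounds that supply skeleton carbons are numbered as starting materials. MeI, NaOMe, protecting-group reagents, (+)-Ipc2BOMe and the catalysts are bought reagents.

**Step 1**
Reactants: 1 catechol (benzene-1,2-diol)
Product: 2 guaiacol (2-methoxyphenol)
Conditions: MeI (1.0 equiv), 1 (1.5 equiv), K2CO3 (1.0 equiv), acetone, reflux, N2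
Reagents that add atoms: iodomethane, CI
Why: Williamson ether synthesis on the catechol monoanion, where excess catechol keeps dimethylation low, leftover catechol washes out with water, and veratrole stays behind when 2 is extracted into aqueous NaOH.

**Step 2**
Reactants: 2 guaiacol
Product: 3 4-iodo-2-methoxyphenol
Conditions: NIS (1.0 equiv), p-TsOH, MeCN, rt
Reagents that add atoms: N-iodosuccinimide, O=C1CCC(=O)N1I
Why: Electrophilic aromatic iodination in which the free OH is the strongest director, so acid-activated NIS delivers iodine para to it.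

**Step 3**
Reactants: 3 4-iodo-2-methoxyphenol
Product: 4 1-(benzyloxy)-4-iodo-2-methoxybenzene
Conditions: BnBr, K2CO3, DMF, rt
Reagents that add atoms: benzyl bromide, BrCc1ccccc1
Why: Williamson O-benzylation of the phenoxide, giving an ether that survives Pd/base, alkaline peroxide and TFA and is removed by hydrogenolysis at the end.

**Step 4**
Reactants: 4 1-(benzyloxy)-4-iodo-2-methoxybenzene; 5 allyl alcohol
Product: 7 3-[4-(benzyloxy)-3-methoxyphenyl]propanal, via the enol 6 (not isolated)
Conditions: Pd(OAc)2 (3 mol %), n-Bu4NCl, NaHCO3, DMF, 45 °C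
Reagents that add atoms: none
Why: Jeffery–Heck arylation of allyl alcohol, in which aryl insertion at the terminal alkene carbon and β-hydride elimination toward the carbinol carbon give enol 6, which tautomerises to the aldehyde.

**Step 5**
Reactants: 7 3-[4-(benzyloxy)-3-methoxyphenyl]propanal; 8 allylmagnesium bromide
Product: 11 (S)-1-[4-(benzyloxy)-3-methoxyphenyl]hex-5-en-3-ol, via allylborane 9 (not isolated), via borinate 10 (not isolated)
Conditions: 8, (+)-Ipc2BOMe, Et2O, −78 °C → rt; then 7, −78 °C; then 3 M NaOH, 30% H2O2, 0 °C → rt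
Reagents that add atoms: none
Why: Brown asymmetric allylboration, in which transmetallation gives allylborane 9 of the (−)-α-pinene series, 9 adds to the Re face of 7 through a closed chair (Zimmerman–Traxler) transition state to give borinate 10, and oxidative cleavage releases the (S)-alcohol (typically 92–96% ee).

**Step 6**
Reactants: 12 p-cresol (4-methylphenol)
Product: 13 2,6-dibromo-4-methylphenol
Conditions: Br2 (2.05 equiv), AcOH, 15 °C → rt
Reagents that add atoms: bromine, BrBr
Why: Electrophilic aromatic bromination in which the OH group directs to both ortho positions because the para position carries the methyl group.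

**Step 7**
Reactants: 13 2,6-dibromo-4-methylphenol
Product: 15 3,5-dibromo-4-hydroxybenzaldehyde, via benzal bromide 14 (not isolated)
Conditions: Br2 (2.1 equiv), o-dichlorobenzene, 150–160 °C; then H2O, 100 °C
Reagents that add atoms: water, O
Why: Thermal side-chain bromination, possible because all activated ring positions are blocked so hot bromine attacks the benzylic methyl twice, followed by hydrolysis of gem-dibromide 14 to the aldehyde.

**Step 8**
Reactants: 15 3,5-dibromo-4-hydroxybenzaldehyde
Product: 16 syringaldehyde (4-hydroxy-3,5-dimethoxybenzaldehyde)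
Conditions: NaOMe (4 equiv), CuCl (15 mol %), DMF–MeOH, 110 °C; then 2 M HCl
Reagents that add atoms: sodium methoxide, [Na+].[O-]C
Why: Copper(I)-catalysed Ullmann-type C–O coupling replaces both aryl bromides by methoxide, while the non-enolisable aldehyde is shielded from base as part of the phenoxide.

**Step 9**
Reactants: 16 syringaldehyde
Product: 17 4-formyl-2,6-dimethoxyphenyl acetate (O-acetylsyringaldehyde)
Conditions: Ac2O, pyridine, CH2Cl2, 0 °C → rt
Reagents that add atoms: acetic anhydride, CC(=O)OC(C)=O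
Why: O-Acylation of the phenol gives an acid-stable, electron-withdrawing mask that makes the aldehyde more electrophilic and falls off during the methanolysis in step 10.

**Step 10**
Reactants: 11 (S)-1-[4-(benzyloxy)-3-methoxyphenyl]hex-5-en-3-ol; 17 4-formyl-2,6-dimethoxyphenyl acetate
Product: 20 (2S,4R,6S)-2-{2-[4-(benzyloxy)-3-methoxyphenyl]ethyl}-6-(4-hydroxy-3,5-dimethoxyphenyl)oxan-4-ol (all-cis), via oxocarbenium ion 18 (not isolated), via trifluoroacetate 19 (not isolated)
Conditions: 17 (1.2 equiv), TFA (10 equiv), CH2Cl2, 0 °C → rt; evaporate with toluene; then K2CO3 (cat.), MeOH, rt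
Reagents that add atoms: trifluoroacetic acid (supplies the C4 oxygen), OC(=O)C(F)(F)F
Why: Prins cyclisation, in which condensation gives the (E)-oxocarbenium ion 18, ring closure runs through a chair with both side chains equatorial and trifluoroacetate adds equatorially, so the untouched (S)-carbinol centre of 11 sets the aryl-bearing carbon and C4 of the all-cis (2S,4R,6S) ester 19, the acetoxy-aryl group curbs 2-oxonia-Cope exchange and benzylic ionisation, and base-catalysed methanolysis then cleaves both esters.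

**Step 11**
Reactants: 20 the all-cis mono-benzyl ether
Product: 21 (2S,4R,6S)-2-(4-hydroxy-3,5-dimethoxyphenyl)-6-[2-(4-hydroxy-3-methoxyphenyl)ethyl]oxan-4-ol (target)
Conditions: H2 (1 atm), 10% Pd/C, EtOAc, rt
Reagents that add atoms: none
Why: Catalytic hydrogenolysis cleaves the aryl benzyl ether much faster than the cyclic secondary benzylic C–O bond of the 2-aryl oxane, and no stereocentre is touched.

**Compound list**
1 | catechol | Oc1ccccc1O | starting material
2 | guaiacol | COc1ccccc1O | intermediate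
3 | 4-iodo-2-methoxyphenol | COc1cc(I)ccc1O | intermediate
4 | 1-(benzyloxy)-4-iodo-2-methoxybenzene | COc1cc(I)ccc1OCc1ccccc1 | intermediate
5 | allyl alcohol | C=CCO | starting material
6 | (E)-3-[4-(benzyloxy)-3-methoxyphenyl]prop-1-en-1-ol (enol, not isolated) | COc1cc(C/C=C/O)ccc1OCc1ccccc1 | intermediate
7 | 3-[4-(benzyloxy)-3-methoxyphenyl]propanal | COc1cc(CCC=O)ccc1OCc1ccccc1 | intermediate
8 | allylmagnesium bromide | C=CC[Mg]Br | starting material
9 | B-allyldiisopinocampheylborane, (−)-α-pinene series (not isolated) | C=CCB([C@H]1C[C@H]2C[C@@H]([C@@H]1C)C2(C)C)[C@H]1C[C@H]2C[C@@H]([C@@H]1C)C2(C)C | intermediate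
10 | diisopinocampheylborinate of 11 (not isolated) | COc1cc(CC[C@H](OB([C@H]2C[C@H]3C[C@@H]([C@@H]2C)C3(C)C)[C@H]2C[C@H]3C[C@@H]([C@@H]2C)C3(C)C)CC=C)ccc1OCc1ccccc1 | intermediate
11 | (S)-1-[4-(benzyloxy)-3-methoxyphenyl]hex-5-en-3-ol | COc1cc(CC[C@H](O)CC=C)ccc1OCc1ccccc1 | intermediate
12 | p-cresol | Cc1ccc(O)cc1 | starting material
13 | 2,6-dibromo-4-methylphenol | Cc1cc(Br)c(O)c(Br)c1 | intermediate
14 | 2,6-dibromo-4-(dibromomethyl)phenol (not isolated) | BrC(Br)c1cc(Br)c(O)c(Br)c1 | intermediate
15 | 3,5-dibromo-4-hydroxybenzaldehyde | O=Cc1cc(Br)c(O)c(Br)c1 | intermediate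
16 | syringaldehyde | COc1cc(C=O)cc(OC)c1O | intermediate
17 | 4-formyl-2,6-dimethoxyphenyl acetate | COc1cc(C=O)cc(OC)c1OC(C)=O | intermediate
18 | (E)-oxocarbenium trifluoroacetate from 11 and 17 (not isolated) | COc1cc(CC[C@H](/[O+]=C/c2cc(OC)c(OC(C)=O)c(OC)c2)CC=C)ccc1OCc1ccccc1.[O-]C(=O)C(F)(F)F | intermediate
19 | (2S,4R,6S)-2-[4-(acetyloxy)-3,5-dimethoxyphenyl]-6-{2-[4-(benzyloxy)-3-methoxyphenyl]ethyl}oxan-4-yl trifluoroacetate (not isolated) | COc1cc(CC[C@H]2C[C@@H](OC(=O)C(F)(F)F)C[C@@H](c3cc(OC)c(OC(C)=O)c(OC)c3)O2)ccc1OCc1ccccc1 | intermediate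
20 | (2S,4R,6S)-2-{2-[4-(benzyloxy)-3-methoxyphenyl]ethyl}-6-(4-hydroxy-3,5-dimethoxyphenyl)oxan-4-ol | COc1cc(CC[C@H]2C[C@@H](O)C[C@@H](c3cc(OC)c(O)c(OC)c3)O2)ccc1OCc1ccccc1 | intermediate
21 | (2S,4R,6S)-2-(4-hydroxy-3,5-dimethoxyphenyl)-6-[2-(4-hydroxy-3-methoxyphenyl)ethyl]oxan-4-ol | COc1cc(CC[C@H]2C[C@@H](O)C[C@@H](c3cc(OC)c(O)c(OC)c3)O2)ccc1O | target

**Total step count:** 11
**Longest linear sequence:** 7 steps (1, 2, 3, 4, 5, 10, 11)

**The three steps most likely to fail**

Step 10 (Prins cyclisation).
- The risks are side-chain exchange and loss of ee through 2-oxonia-Cope rearrangement, and attack of the electron-rich benzyloxy-methoxy ring on the cation.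
- The fallback first ties the two halves together as an ester. It then generates the cation without free aldehyde or water (segment-coupling Prins). It sets out from 16 and uses 11.
- Compound 16 is benzylated (BnBr, K2CO3, DMF) to 4-(benzyloxy)-3,5-dimethoxybenzaldehyde F1.
- Pinnick oxidation (NaClO2, NaH2PO4, 2-methyl-2-butene) gives 4-(benzyloxy)-3,5-dimethoxybenzoic acid F2.
- Steglich esterification with 11 (DCC, DMAP, CH2Cl2) gives (3S)-1-[4-(benzyloxy)-3-methoxyphenyl]hex-5-en-3-yl 4-(benzyloxy)-3,5-dimethoxybenzoate F3.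
- DIBAL-H at −78 °C gives the diisobutylaluminium hemiacetal F4. It is acetylated in the same flask (Ac2O, pyridine, DMAP) to the α-acetoxy ether F5.
- BF3·OEt2/AcOH at 0 °C ionises it and closes the ring to the all-cis oxan-4-yl acetate F6.
- K2CO3/MeOH gives the all-cis bis-benzyl ether F7.
- Hydrogenolysis as in step 11 removes both benzyl groups, so the fallback comes back to the route at 21.

Step 4 (Heck reaction with allyl alcohol).
- The risks are the branched 2-arylpropanal, a second arylation, and aldol self-condensation of 7.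
- The fallback replaces the Pd chemistry by a polar C–C bond formation. It sets out from 4.
- Iodine–lithium exchange (n-BuLi, THF, −78 °C) gives [4-(benzyloxy)-3-methoxyphenyl]lithium F8.
- This opens oxetane in the presence of BF3·OEt2 (aq NH4Cl quench) to 3-[4-(benzyloxy)-3-methoxyphenyl]propan-1-ol F9.
- Parikh–Doering oxidation (SO3·pyridine, DMSO, Et3N) then comes back to the route at 7.

Step 7 (side-chain bromination at 150 °C).
- The risks are tar formation, incomplete dibromination and awkward handling.
- The fallback inverts the order so that the methyl group is oxidised only after the ring has become electron-rich. It sets out from 13.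
- Cu-catalysed methoxylation (NaOMe, CuCl, DMF–MeOH, 110 °C) gives 2,6-dimethoxy-4-methylphenol F10.
- DDQ (2.2 equiv) in aqueous dioxane dehydrogenates this p-cresol, first to 4-(hydroxymethyl)-2,6-dimethoxyphenol F11 and then further to the aldehyde. The fallback comes back to the route at 16.

**Further compounds**
F1 | step 10 | 4-(benzyloxy)-3,5-dimethoxybenzaldehyde | COc1cc(C=O)cc(OC)c1OCc1ccccc1
F2 | step 10 | 4-(benzyloxy)-3,5-dimethoxybenzoic acid | COc1cc(C(=O)O)cc(OC)c1OCc1ccccc1
F3 | step 10 | (3S)-1-[4-(benzyloxy)-3-methoxyphenyl]hex-5-en-3-yl 4-(benzyloxy)-3,5-dimethoxybenzoate | COc1cc(CC[C@H](OC(=O)c2cc(OC)c(OCc3ccccc3)c(OC)c2)CC=C)ccc1OCc1ccccc1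
F4 | step 10 | diisobutylaluminium hemiacetal (from F3, both epimers at the acetal carbon) | COc1cc(CC[C@H](OC(O[Al](CC(C)C)CC(C)C)c2cc(OC)c(OCc3ccccc3)c(OC)c2)CC=C)ccc1OCc1ccccc1
F5 | step 10 | α-acetoxy ether (both epimers at the acetal carbon) | COc1cc(CC[C@H](OC(OC(C)=O)c2cc(OC)c(OCc3ccccc3)c(OC)c2)CC=C)ccc1OCc1ccccc1
F6 | step 10 | all-cis oxan-4-yl acetate, (2S,4R,6S) | COc1cc(CC[C@H]2C[C@@H](OC(C)=O)C[C@@H](c3cc(OC)c(OCc4ccccc4)c(OC)c3)O2)ccc1OCc1ccccc1
F7 | step 10 | all-cis bis-benzyl ether, (2S,4R,6S)-oxan-4-ol | COc1cc(CC[C@H]2C[C@@H](O)C[C@@H](c3cc(OC)c(OCc4ccccc4)c(OC)c3)O2)ccc1OCc1ccccc1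
F8 | step 4 | [4-(benzyloxy)-3-methoxyphenyl]lithium | [Li]c1ccc(OCc2ccccc2)c(OC)c1
F9 | step 4 | 3-[4-(benzyloxy)-3-methoxyphenyl]propan-1-ol | COc1cc(CCCO)ccc1OCc1ccccc1
F10 | step 7 | 2,6-dimethoxy-4-methylphenol | COc1cc(C)cc(OC)c1O
F11 | step 7 | 4-(hydroxymethyl)-2,6-dimethoxyphenol | COc1cc(CO)cc(OC)c1O
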